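**Retrosynthetic overview**
1. Last bond made: C4'–O of the ring-B catechol, by ortho-oxygenation of a 3'-phenol at its only free ortho C–H through an o-quinone, then reduction (key step).
2. Before it: both aryl–prenyl bonds, made together from a 2',6'-dibromide by twofold linear-selective Negishi coupling.
3. Ring C is closed at O1–C2 (a C–O bond) when a deoxybenzoin takes up one carbon from DMF; the deoxybenzoin comes from Friedel–Crafts acylation of phloroglucinol with a dibromoarylacetic acid.
4. The acid comes from (3,5-dimethoxyphenyl)acetic acid by mono-O-demethylation, then dibromination at the two carbons flanking the side chain.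
5. Ring order: rings A and B are bought as benzenes; ring C is the only ring formed (third step).

Assumption: the SMILES defines no stereocentre and no stereo double bond (rotation about C3–C1' is not specified), so the target is treated as achiral and no stereocontrol is needed.

**Step 1**
Reactants: 1 (3,5-dimethoxyphenyl)acetic acid
Product: 2 (3-hydroxy-5-methoxyphenyl)acetic acid
Conditions: NaSEt (3 equiv), DMF, 140 °C, 3 h; then 1 M HCl
Reagents that add atoms: none
Why: Nucleophilic SN2 O-demethylation by thiolate stops after one of the two equivalent ethers because the phenoxide formed makes loss of a second aryloxide from the same ring much slower; no stereocentre is formed.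

**Step 2**
Reactants: 2 (3-hydroxy-5-methoxyphenyl)acetic acid
Product: 3 (2,6-dibromo-3-hydroxy-5-methoxyphenyl)acetic acid
Conditions: NBS (2.05 equiv), MeCN, −10 °C to rt
Reagents that add atoms: N-bromosuccinimide, O=C1CCC(=O)N1Br
Why: Electrophilic aromatic bromination goes to the two carbons flanking the side chain (each ortho to one oxygen and para to the other), while the carbon between OH and OMe is the slowest site, as in resorcinol ethers, so two equivalents stop at the 2,6-dibromide.

**Step 3**
Reactants: 3 (2,6-dibromo-3-hydroxy-5-methoxyphenyl)acetic acid, 4 phloroglucinol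
Product: 6 3-(2,6-dibromo-3-hydroxy-5-methoxyphenyl)-5,7-dihydroxy-4H-chromen-4-one, via deoxybenzoin 5 (not isolated)
Conditions: 4 (1.1 equiv), BF3·OEt2, 85 °C, 2 h; then DMF, MsCl, 60 °C, 2 h; aq NaOAc
Reagents that add atoms: N,N-dimethylformamide, CN(C)C=O
Why: BF3-mediated Friedel–Crafts C-acylation of phloroglucinol gives deoxybenzoin 5, whose activated CH2 is formylated by the DMF/MsCl Vilsmeier-type reagent, and the ortho phenol oxygen then closes ring C on the new carbon with loss of dimethylamine (one-pot deoxybenzoin isoflavone synthesis, C–O ring closure).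

**Step 4**
Reactants: 6 3-(2,6-dibromo-3-hydroxy-5-methoxyphenyl)-5,7-dihydroxy-4H-chromen-4-one
Product: 7 5,7-dihydroxy-3-[3-hydroxy-5-methoxy-2,6-bis(3-methylbut-2-en-1-yl)phenyl]-4H-chromen-4-one
Conditions: prenylzinc bromide C5H9ZnBr (6 equiv, THF), Pd(OAc)2 (5 mol %), CPhos (2-dicyclohexylphosphino-2',6'-bis(dimethylamino)biphenyl, 10 mol %), THF, 0 °C to rt; aq NH4Cl
Reagents that add atoms: prenylzinc bromide, CC(C)=CC[Zn]Br
Why: Twofold Negishi coupling in which the bulky biarylphosphine makes reductive elimination from the primary sigma-prenyl aryl palladium fast, so the linear prenyl arene forms at both bromides; the three acidic OH groups become zinc phenoxides (hence the excess reagent), which also make the chromone carbonyl less electrophilic.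

**Step 5**
Reactants: 7 5,7-dihydroxy-3-[3-hydroxy-5-methoxy-2,6-bis(3-methylbut-2-en-1-yl)phenyl]-4H-chromen-4-one
Product: 9 erythbigenin, via o-quinone 8 (not isolated)
Conditions: IBX (1.2 equiv), DMF, 0 °C to rt, 1 h; then aq Na2S2O4 (5 equiv), rt, 15 min, under argon
Reagents that add atoms: 2-iodoxybenzoic acid (IBX), O=C1OI(=O)(O)c2ccccc12
Why: Proposed new method: IBX ortho-oxygenation has not been shown on a 3-alkoxyphenol where the oxygen must enter the C–H between OH and OMe while the other ortho carbon carries a prenyl group, nor on an unprotected prenylated 5,7-dihydroxyisoflavone; the electron-rich 3'-phenol (not the electron-poor, hydrogen-bonded ring-A phenols) exchanges onto pentavalent iodine, the I=O oxygen is passed intramolecularly to C4' (C2' is quaternary and shielded by the twisted chromone), tautomerisation and loss of 2-iodobenzoic acid give o-quinone 8, which dithionite reduces in the same flask before it can tautomerise to a quinone methide; the closest known reaction type is IBX oxidation of simple electron-rich phenols to o-quinones followed by reduction to catechols, and no stereocentre is formed.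

**Compound list**
1 | (3,5-dimethoxyphenyl)acetic acid | COc1cc(CC(=O)O)cc(OC)c1 | starting material
2 | (3-hydroxy-5-methoxyphenyl)acetic acid | COc1cc(O)cc(CC(=O)O)c1 | intermediate
3 | (2,6-dibromo-3-hydroxy-5-methoxyphenyl)acetic acid | OC(=O)Cc1c(Br)c(O)cc(OC)c1Br | intermediate
4 | phloroglucinol (benzene-1,3,5-triol) | Oc1cc(O)cc(O)c1 | starting material
5 | 2-(2,6-dibromo-3-hydroxy-5-methoxyphenyl)-1-(2,4,6-trihydroxyphenyl)ethan-1-one (deoxybenzoin, not isolated) | COc1cc(O)c(Br)c(CC(=O)c2c(O)cc(O)cc2O)c1Br | intermediate
6 | 3-(2,6-dibromo-3-hydroxy-5-methoxyphenyl)-5,7-dihydroxy-4H-chromen-4-one | COc1cc(O)c(Br)c(-c2coc3cc(O)cc(O)c3c2=O)c1Br | intermediate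
7 | 5,7-dihydroxy-3-[3-hydroxy-5-methoxy-2,6-bis(3-methylbut-2-en-1-yl)phenyl]-4H-chromen-4-one | COc1cc(O)c(CC=C(C)C)c(-c2coc3cc(O)cc(O)c3c2=O)c1CC=C(C)C | intermediate
8 | 5,7-dihydroxy-3-[5-methoxy-2,6-bis(3-methylbut-2-en-1-yl)-3,4-dioxocyclohexa-1,5-dien-1-yl]-4H-chromen-4-one (o-quinone, not isolated) | COC1=C(CC=C(C)C)C(c2coc3cc(O)cc(O)c3c2=O)=C(CC=C(C)C)C(=O)C1=O | intermediate
9 | erythbigenin, 3-[3,4-dihydroxy-5-methoxy-2,6-bis(3-methylbut-2-en-1-yl)phenyl]-5,7-dihydroxy-4H-chromen-4-one | COc1c(O)c(O)c(CC=C(C)C)c(-c2coc3cc(O)cc(O)c3c2=O)c1CC=C(C)C | target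

**Step count**
Total steps: 5. Longest linear sequence: 5 steps (1 to 9).

**Steps most likely to fail**

Step 5 (the proposed new oxygenation). Oxygen could be delivered to the prenyl-bearing C2' instead of C4', or quinone 8 could tautomerise toward a quinone methide and cyclise onto a prenyl group. The fallback uses known chemistry and carries the C4' oxygen from the start, so the last oxidation is the known IBX oxidative demethylation of a 2-methoxyphenol. It sets out from phloroglucinol 4 and comes back to the route at o-quinone 8.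
- Commercial (4-hydroxy-3,5-dimethoxyphenyl)acetic acid F1 is dibrominated with NBS (2.05 equiv, MeCN) at its only two free ring carbons to give (2,6-dibromo-4-hydroxy-3,5-dimethoxyphenyl)acetic acid F2.
- F2 and 4 under the step 3 conditions give the deoxybenzoin 2-(2,6-dibromo-4-hydroxy-3,5-dimethoxyphenyl)-1-(2,4,6-trihydroxyphenyl)ethan-1-one F3 (not isolated) and then 3-(2,6-dibromo-4-hydroxy-3,5-dimethoxyphenyl)-5,7-dihydroxy-4H-chromen-4-one F4.
- Negishi coupling as in step 4 gives 5,7-dihydroxy-3-[4-hydroxy-3,5-dimethoxy-2,6-bis(3-methylbut-2-en-1-yl)phenyl]-4H-chromen-4-one F5.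
- IBX (DMF, rt) oxygenates one of the two equivalent methoxy-bearing ortho carbons of F5 and expels methanol, so no regiochemical choice arises, and gives the same o-quinone 8; Na2S2O4 reduces it to 9.

Step 4 (twofold Negishi prenylation). The second coupling is at a doubly flanked carbon, three acidic OH groups consume reagent, and the allylic zinc could add to the chromone. The fallback sets out from 6 and comes back at 7.
- Twofold Stille allylation of 6 with allyltributylstannane (Pd(PPh3)4, DMF, 100 °C), which tolerates free phenols and the chromone, gives 5,7-dihydroxy-3-[3-hydroxy-5-methoxy-2,6-di(prop-2-en-1-yl)phenyl]-4H-chromen-4-one F6.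
- Olefin cross-metathesis with excess 2-methylbut-2-ene (second-generation Grubbs catalyst, RuCl2(H2IMes)(PCy3)(=CHPh), CH2Cl2, 40 °C) turns both allyl groups into prenyl groups and gives 7.

Step 2 (dibromination of the free phenol 2). Bromination at the carbon between OH and OMe, or over-bromination, would give isomers that are hard to remove. The fallback sets out from 1 and comes back at 3, brominating before the phenol is unmasked.
- NBS (2.05 equiv, MeCN) on 1 gives (2,6-dibromo-3,5-dimethoxyphenyl)acetic acid F7; the carbon between the two methoxy groups is the least reactive, as in 1,3-dimethoxybenzene.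
- BBr3 (CH2Cl2, −78 to 0 °C, stopped at partial conversion, F7 recycled) removes one of the two equivalent methyl groups and gives 3.

**Further compounds**
F1 | step 5 | (4-hydroxy-3,5-dimethoxyphenyl)acetic acid | COc1cc(CC(=O)O)cc(OC)c1O
F2 | step 5 | (2,6-dibromo-4-hydroxy-3,5-dimethoxyphenyl)acetic acid | COc1c(O)c(OC)c(Br)c(CC(=O)O)c1Br
F3 | step 5 | 2-(2,6-dibromo-4-hydroxy-3,5-dimethoxyphenyl)-1-(2,4,6-trihydroxyphenyl)ethan-1-one | COc1c(O)c(OC)c(Br)c(CC(=O)c2c(O)cc(O)cc2O)c1Br
F4 | step 5 | 3-(2,6-dibromo-4-hydroxy-3,5-dimethoxyphenyl)-5,7-dihydroxy-4H-chromen-4-one | COc1c(O)c(OC)c(Br)c(-c2coc3cc(O)cc(O)c3c2=O)c1Br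
F5 | step 5 | 5,7-dihydroxy-3-[4-hydroxy-3,5-dimethoxy-2,6-bis(3-methylbut-2-en-1-yl)phenyl]-4H-chromen-4-one | COc1c(O)c(OC)c(CC=C(C)C)c(-c2coc3cc(O)cc(O)c3c2=O)c1CC=C(C)C
F6 | step 4 | 5,7-dihydroxy-3-[3-hydroxy-5-methoxy-2,6-di(prop-2-en-1-yl)phenyl]-4H-chromen-4-one | COc1cc(O)c(CC=C)c(-c2coc3cc(O)cc(O)c3c2=O)c1CC=C
F7 | step 2 | (2,6-dibromo-3,5-dimethoxyphenyl)acetic acid | COc1cc(OC)c(Br)c(CC(=O)O)c1Br
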